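The constants are those of an exercise; the run is a simulation.

One ratio of rate constants carries our reckoning of this flask.

    first end groups + second end groups → links (k1 = 0.27 M⁻¹ s⁻¹)
    second end groups → decomposed reagent (k2 = 0.026 s⁻¹)
    first end groups → decomposition product (k3 = 4.9 × 10⁻⁵ s⁻¹)

first end groups 0.25 M; second end groups 0.250 M; time 50 min

- each molecule carries two end groups: a chain counts once for every two ends that are left, dead ends included; the units are half of the end groups of the two monomers charged
- run time (flask): 50 min

* average number of monomer units in a chain (unreacted monomers counted as chains of one) at 50 min
* part of the first end groups that has reacted at 50 min

With equal charges each link takes one end of each kind, so in this flask dp is one over x, the unlinked fraction of the first end groups. Our zero of the scale is x at nought, where dp has no bound, and step 2 pulls x above it by using second end groups without making links. Second end groups divide between steps 1 and 2, and K = 0.0963 M is the concentration of first end groups at which both steps use them equally. While they last we set step 3 aside, because its half-life of 3.93 h is far longer than their 0.444 min.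

Dividing the two rate equations and setting c(second end groups) to nought gives x = −w ln x, with w = K/c(first end groups) = 0.385. Taking ln x as minus one gives x = w and dp 2.60. That is the weak link, so we put w back into the logarithm and get 0.367, which is lower. The mean of the two, 0.376, gives dp 2.66. The half-life of second end groups is short against 50 min, so step 3 then acts on the unlinked first end groups through the run, which gives c 67.5%. Dead ends still count, so dp stays.

The forecast gave dp 2.65 (2.6 to 2.7) and c 67.5% (67% to 68%), from “Second end groups die quickly”. Our dp lies inside its range, below the high end.

The flask gives dp 2.66 and c 67.5%. In the neighbour flask with 1.0 M of second end groups, the same integration keeps K, and the excess of the charged second end groups over the charged first end groups enters the exponent. With the charges of that flask this gives x near exp(−(c(second end groups) − c(first end groups))/K), and step 3 brings it to 0.0358%. That neighbour flask holds 0.036% of its first end groups at 50.0 min, with dp 1.67.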